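Conventions used throughout: carbons are numbered C1–C20 as in the target (C20 = exocyclic CH2; ring A = C10–C14; ring B = C8, C9, C10, C14, C15, C16; ring C = C1–C11). The β-face is the face of the hydrindane that carries the C14 methyl; the α-face is the opposite one.

## The problem

The target 39 is a cis-fused hydrindene whose C8 and C11 are joined by the seven-carbon bridge C1–C7. Ring C is therefore an eleven-membered carbocycle that holds the tetrasubstituted C8=C9 bond as a trans element, an E C2=C3 alkene and a methylene group on C1. Of the seven stereocentres, the quaternary C14 is the anchor. In the flat bicyclic enone it directs reagents to the α-face, which suits the C16 oxygen (α) but not the C15 oxygen (β, cis to the methyl). C15 can therefore only be set by delivering hydrogen, not oxygen, to the α-face, that is by reduction of a C15 ketone. C10–H (β) follows from conjugate reduction of the ring B enone, and C11 (C1 on the α-face) has no neighbouring handle except an oxygen at C13. C7 and C5 lie on the bridge, out of reach of the ring stereocentres, and need reagent control and a desymmetrised building block. The cross-conjugated 2-substituted 1,3-diene (sensitive to acid, oxidants and dienophiles), the allylic C7 acetate next to a tetrasubstituted alkene, and the vicinal C15 acetate/C16 hydroxyl pair (acyl migration under base) must all appear late. Direct C–C closure of the eleven-membered ring is the step most likely to fail. The structure offers a way round it: C11 is flanked in ring A by C12–C13, so an α-oxygen on C13 together with a C11=C12 double bond makes C11 the far terminus of an allylic ether. If that oxygen also carries C1, which is allylic to C2=C3, the C1 carbanion can move from oxygen to C11, copying the C13 configuration and contracting a large ether ring to ring C.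

## Retrosynthesis

**End game.** The methylene group, the two acetates and the free C16 hydroxyl of 39 are removed first. The diene is traced to the C1 enone 35 (methylenation), the acetates to triethylsilyl ethers, and the saturated C12–C13 bond to the cyclopentene of carbinol 33. This takes every fragile group out of the problem and leaves a ring C carbinol with a C12=C13 double bond, which is the signature of a [2,3]-shift.

**C1–C11 (key cut).** Carbinol 33 is opened to the macrocyclic ether 32, in which oxygen links C1 and C13 and ring A carries C11=C12. Compared with cutting C1–C2 or C7–C8 of ring C directly, this cut replaces a medium-ring C–C closure by contraction of a thirteen-membered ether (fourteen atoms if counted through C11=C12–C13) through a five-membered transition state. It also sets C11 by transfer from C13. The forward reaction must deprotonate C1 only and rearrange in the [2,3] rather than the [1,2] sense.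

**C1–O.** Ether 32 is cut at the C1–O bond to the bromo alcohol 31, made from diol 30. A Williamson closure keeps the C13 configuration and the E geometry, both of which are fixed beforehand. Closing the large ring at C7–C8 instead would leave C7 uncontrolled inside a macrocycle.

**C7–C8.** Diol 30 comes from the (7S)-alcohol 28, which is traced through enone 27 to the Nozaki–Hiyama–Kishi union of enol triflate 18 with aldehyde 25 (adducts 26). The cut separates a bicyclic core carrying all ring stereocentres from a chain carrying C5. The forward sequence only has to be chemoselective for the aldehyde; C7 is then set by reagent control.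

**C13 and C15 carbinols.** Benzoate 18 comes from diol 17, which arises from the enone–ketone 15 by two reductions in sequence (16, then 17). The ring A enone is reduced from the β-face, and the resulting 13α-hydroxyl then delivers hydride to the α-face of the C15 ketone. This turns the α-oxygen that osmium places on C15 into the required β-oxygen. Enone 15 is obtained from diketone 14 and ketone 13, both derived from enol triflate 12.

**Ring B.** Triflate 12 is traced to the silyl ether 9 and diol 8 of the cross-conjugated dienone 7. Conjugate reduction of the tetrasubstituted enone sets C10 and gives the C8 enolate regiospecifically, and dihydroxylation of the flat dienone sets C16. Dienone 7 comes from ketal 5 of enedione 4.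

**Bicycle.** Enedione 4 is the amino-acid-mediated aldol condensation product of triketone 3, itself the Michael adduct of 1 and 2. This maps the C9 methyl, the C8 carbonyl and the C13 carbonyl onto the target without adjustment.

**Chain.** Aldehyde 25 comes from hydroxy enoate 24, lactol 23 and lactone 22, which is derived from hemiester 20 by desymmetrisation of anhydride 19. The symmetric anhydride supplies C3–C7 and the C5 methyl in one reagent-controlled step.

## Roads not taken

**Alternative 1:** Heck closure of ring B. The cut is C9–C10. A Z-iodoenone A1 carrying a cyclopentene with the quaternary C14 would, under Pd(OAc)2/PPh3, undergo insertion of zerovalent palladium into C9–I, 6-exo carbopalladation of the ring A alkene and β-hydride loss to give the dienone A2 with C11=C12.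
- Merits: the tether enforces the cis ring fusion, the step is catalytic, and the β-oxygen at C15 is installed by acyclic chemistry before ring B exists. In that respect this road is better than the chosen plan, which spends steps 5, 8 and 12 on C15.
- Weak points: the enantiopure cyclopentene bearing C14 has to be made by other means. A2 has no C7 on C8. C11 would have to be created afterwards by face-selective reduction of a trisubstituted alkene. Ring C is left entirely open, so the medium ring is only postponed.
- What the chosen plan sets against it: C11 arises by chirality transfer and ring C by contraction, in the same step.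

**Alternative 2:** Stille macrocyclisation. The cut is C1–C2. The seco iodide–stannane A3 would close under Pd2(dba)3/AsPh3 to A4, the C16 silyl ether of the target.
- Merits: the diene forms as the ring closes, the acetates are already in place, and one deprotection finishes the synthesis. The chosen plan needs six steps after its key step, so this road is clearly better in step economy after ring closure.
- Weak points: it is a direct end-to-end closure of an eleven-membered ring containing two trans double bonds, with the entropic cost, transannular strain and dimerisation that go with it. The alkenyl iodide is 1,1-disubstituted and sits next to the C11 stereocentre, which must have been set by separate chemistry.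
- What the chosen plan sets against it: ring C is formed from an unstrained larger ring through a five-membered transition state, and C11 is set in the same event.

Key step: step 26

Assumption: 1,4-bis(dihydroquininyl)anthraquinone, (DHQ)2AQN, is taken to give the (R)-hemiester 20; if the sense is the opposite, the pseudoenantiomeric (DHQD)2AQN is used.
Remark: the C1 carbinol of 33 and 34 is drawn as one epimer for definiteness; this centre is erased in step 28.

## Route

Step 1
Reactants: 1 2-methylcyclopentane-1,3-dione; 2 pent-1-en-3-one
Product: 3 2-methyl-2-(3-oxopentyl)cyclopentane-1,3-dione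
Conditions: H2O, AcOH (cat.), 70 °C
Reagents that add atoms: none
Why: Michael addition of the acidic cyclic 1,3-dione to the enone, the standard first stage of a Hajos–Parrish-type annulation; no stereocentre is formed.

Step 2
Reactants: 3 triketone
Product: 4 (R)-4,7a-dimethyl-2,3,7,7a-tetrahydro-1H-indene-1,5(6H)-dione
Conditions: D-phenylalanine (1 equiv), (+)-camphorsulfonic acid (0.5 equiv), DMF, 30 → 70 °C
Reagents that add atoms: none
Why: Amino-acid-mediated intramolecular aldol condensation (Hajos–Parrish type); the enamine of the D-amino acid selects one of the enantiotopic ring carbonyls and sets C14 as R, and the acid dehydrates the ketol to the C9=C10 enone.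

Step 3
Reactants: 4 enedione
Product: 5 C13 ethylene ketal of 4
Conditions: (Me3SiOCH2)2, Me3SiOTf (cat.), CH2Cl2, −78 → −20 °C
Reagents that add atoms: 1,2-bis(trimethylsilyloxy)ethane, C[Si](C)(C)OCCO[Si](C)(C)C
Why: Silyl-transfer ketalisation under Me3SiOTf catalysis converts saturated ketones and leaves conjugated enones alone, so only the C13 carbonyl is masked.

Step 4
Reactants: 5 ketal enone
Product: 7 cross-conjugated dienone (C15=C16 and C9=C10), via trimethylsilyl dienol ether 6 (not isolated)
Conditions: LiN(i-Pr)2, Me3SiCl, THF, −78 °C; then Pd(OAc)2, MeCN, rt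
Reagents that add atoms: none
Why: Saegusa–Ito oxidation; the amide base removes the kinetic α′ proton at C16, and divalent palladium dehydrogenates the silyl dienol ether to the C15=C16 enone.

Step 5
Reactants: 7 dienone
Product: 8 15α,16α-diol
Conditions: OsO4 (cat.), N-methylmorpholine N-oxide, citric acid, t-BuOH/H2O, rt
Reagents that add atoms: osmium tetroxide, O=[Os](=O)(=O)=O; N-methylmorpholine N-oxide, C[N+]1([O-])CCOCC1; water, O
Why: Upjohn dihydroxylation; OsO4 adds to the disubstituted C15=C16 bond rather than the tetrasubstituted C9=C10 bond and approaches the flat dienone from the α-face, opposite the angular methyl. C16 thereby receives its final configuration; C15 is corrected in steps 8 and 12.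

Step 6
Reactants: 8 diol
Product: 9 16-O-tert-butyldimethylsilyl ether
Conditions: t-BuMe2SiCl, imidazole, DMF, 0 °C
Reagents that add atoms: tert-butyldimethylsilyl chloride, CC(C)(C)[Si](C)(C)Cl
Why: Selective silylation; the C16 hydroxyl next to the ketone reacts, while the neopentyl C15 hydroxyl beside the quaternary C14 does not.

Step 7
Reactants: 9 silyl ether enone
Product: 12 cis-fused C8 enol triflate (C8=C9; 15α-OH; 16α-OTBS; C13 ketal), via bis-silylated enol ether 10 (not isolated), via silylated enol triflate 11 (not isolated)
Conditions: [(Ph3P)CuH]6 (cat.), PhMe2SiH, toluene, rt; MeLi, THF, 0 °C; PhNTf2, −78 °C → rt; aq. NH4Cl, then citric acid, MeOH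
Reagents that add atoms: N-phenylbis(trifluoromethanesulfonimide), O=S(=O)(N(c1ccccc1)S(=O)(=O)C(F)(F)F)C(F)(F)F
Why: Copper hydride 1,4-hydrosilylation delivers hydride to C10 from the β-face, the normal course for this enone class and reinforced here by the axial 15α-oxygen, so the ring fusion is cis. The regiodefined silyl enol ether is converted by MeLi into the lithium enolate and trapped as the C8 enol triflate (enolate triflation); the labile silyl ether formed in passing at C15 is cleaved in the acidic methanol work-up.

Step 8
Reactants: 12 hydroxy enol triflate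
Product: 13 C15 ketone
Conditions: Dess–Martin periodinane, NaHCO3, CH2Cl2, rt
Reagents that add atoms: none
Why: Dess–Martin oxidation of a hindered secondary alcohol; with C8 now an enol triflate the new ketone has no 1,3-dicarbonyl partner and serves as the handle for inverting C15.

Step 9
Reactants: 13 ketal ketone
Product: 14 C13,C15-diketone
Conditions: p-TsOH·H2O (cat.), acetone/H2O, rt
Reagents that add atoms: water, O
Why: Acid-catalysed ketal hydrolysis; the non-enolisable 2,2-disubstituted 1,3-diketone, the enol triflate and the secondary silyl ether tolerate dilute acid.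

Step 10
Reactants: 14 diketone
Product: 15 ring A enone (C11=C12 conjugated to C13=O) with C15 ketone
Conditions: 2-iodoxybenzoic acid (IBX), 4-methoxypyridine N-oxide, DMSO, rt
Reagents that add atoms: none
Why: IBX dehydrogenation of a ketone through its enol; only the C13 ketone has an α-CH2–CH2 unit, and the metal-free oxidant leaves the enol triflate untouched.

Step 11
Reactants: 15 enone ketone
Product: 16 13α-allylic alcohol (C15 ketone retained)
Conditions: NaBH4, CeCl3·7H2O, MeOH, −78 °C
Reagents that add atoms: none
Why: Luche reduction; CeCl3 promotes 1,2-reduction of the conjugated ketone ahead of the hindered C15 ketone. Hydride should approach C13 anti to the C14–C15 acyl branch, the larger and more electron-poor α-substituent, that is from the β-face, giving the hydroxyl on the α-face (trans to the C14 methyl).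

Step 12
Reactants: 16 hydroxy ketone
Product: 17 13α,15β-diol
Conditions: Me4NBH(OAc)3, MeCN/AcOH, −30 → 0 °C
Reagents that add atoms: none
Why: Hydroxyl-directed triacetoxyborohydride reduction (Evans–Saksena type); the borohydride bound to the 13α-oxygen can reach the C15 carbonyl only from the α-face of ring B, on which C13 lies, so the C15 hydroxyl ends on the β-face, cis to the methyl and trans to the C16 oxygen. Undirected carbonyls and the triflate are inert to this reagent.

Step 13
Reactants: 17 diol
Product: 18 13α-benzoate (15β-OH free)
Conditions: BzCl (1.1 equiv), pyridine, 4-(dimethylamino)pyridine (cat.), CH2Cl2, −20 → 0 °C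
Reagents that add atoms: benzoyl chloride, O=C(Cl)c1ccccc1
Why: Selective acylation of the allylic cyclopentenol; the C15 hydroxyl, wedged between the quaternary C14 and the silyloxy-bearing C16, stays free. The benzoate shields C13–OH from the allylic oxidation in step 20.

Step 14
Reactants: 19 3-methylglutaric anhydride
Product: 20 methyl hydrogen (R)-3-methylglutarate
Conditions: (DHQ)2AQN (cat.), MeOH, Et2O, −40 °C
Reagents that add atoms: methanol, CO
Why: Alkaloid-catalysed desymmetrising methanolysis of a prochiral anhydride; the catalyst acts as a chiral general base and selects one of the enantiotopic carbonyls, which fixes C5.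

Step 15
Reactants: 20 hemiester
Product: 22 (R)-4-methyltetrahydro-2H-pyran-2-one, via hydroxy ester 21 (not isolated)
Conditions: BH3·SMe2, THF, 0 °C → rt; then p-TsOH (cat.), CH2Cl2, rt
Reagents that add atoms: none
Why: Borane reduces the carboxylic acid in the presence of the ester, and the hydroxy ester lactonises under acid; the stereocentre is not touched.

Step 16
Reactants: 22 lactone
Product: 23 (4R)-4-methyltetrahydro-2H-pyran-2-ol (anomer mixture)
Conditions: i-Bu2AlH, CH2Cl2, −78 °C
Reagents that add atoms: none
Why: Half-reduction of a lactone to the lactol at low temperature through the stable aluminium hemiacetal.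

Step 17
Reactants: 23 lactol
Product: 24 ethyl (2E,5S)-7-hydroxy-5-methylhept-2-enoate
Conditions: Ph3P=CHCO2Et, PhCO2H (cat.), toluene, 80 °C
Reagents that add atoms: ethyl (triphenylphosphoranylidene)acetate, CCOC(=O)C=P(c1ccccc1)(c1ccccc1)c1ccccc1
Why: Wittig olefination of the open hydroxy aldehyde form of the lactol with a stabilised ylide gives the E enoate; the neutral medium avoids oxa-Michael closure of the liberated alcohol.

Step 18
Reactants: 24 hydroxy enoate
Product: 25 ethyl (2E,5S)-5-methyl-7-oxohept-2-enoate
Conditions: Dess–Martin periodinane, NaHCO3, CH2Cl2, 0 °C → rt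
Reagents that add atoms: none
Why: Dess–Martin oxidation of a primary alcohol to the aldehyde under buffered, non-basic conditions.

Step 19
Reactants: 18 enol triflate benzoate; 25 aldehyde
Product: 26 C7 allylic alcohols (both C7 epimers)
Conditions: CrCl2 (excess), NiCl2 (cat.), DMF, rt
Reagents that add atoms: none
Why: Nozaki–Hiyama–Kishi coupling; zerovalent nickel inserts into the enol triflate, the alkenyl group passes to trivalent chromium and adds to the aldehyde only, so enoate, benzoate, silyl ether and the free C15 hydroxyl are tolerated. C7 is formed without control and is corrected in steps 20 and 21.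

Step 20
Reactants: 26 allylic alcohols
Product: 27 C7 enone
Conditions: MnO2, CH2Cl2, rt
Reagents that add atoms: none
Why: MnO2 oxidises allylic alcohols selectively; the saturated, hindered C15 hydroxyl is not affected.

Step 21
Reactants: 27 enone
Product: 28 (7S)-allylic alcohol
Conditions: (R)-2-methyl-CBS-oxazaborolidine (0.5 equiv), catecholborane, toluene, −78 °C
Reagents that add atoms: none
Why: Corey–Bakshi–Shibata reduction; the α-branched alkenyl group acts as the large and the C6 methylene as the small substituent, so the (R)-catalyst should deliver hydride to give the 7S carbinol. Catecholborane leaves the esters untouched.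

Step 22
Reactants: 28 diol
Product: 29 7,15-bis(triethylsilyl) ether
Conditions: Et3SiOTf, 2,6-lutidine, CH2Cl2, −78 → 0 °C
Reagents that add atoms: triethylsilyl trifluoromethanesulfonate, CC[Si](CC)(CC)OS(=O)(=O)C(F)(F)F
Why: Silyl triflate with a hindered base silylates both the allylic C7 and the neopentyl C15 hydroxyl without forming an alkoxide that could add to the enoate.

Step 23
Reactants: 29 ester benzoate
Product: 30 C1,C13-diol
Conditions: i-Bu2AlH (excess), CH2Cl2, −78 °C
Reagents that add atoms: none
Why: The aluminium hydride reduces the enoate 1,2 to the E allylic alcohol and cleaves the benzoate in the same operation; silyl ethers are stable.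

Step 24
Reactants: 30 diol
Product: 31 C1 allylic bromide (13α-OH free)
Conditions: CBr4, PPh3, CH2Cl2, −30 °C
Reagents that add atoms: carbon tetrabromide, BrC(Br)(Br)Br
Why: Appel bromination; at low temperature the primary allylic alcohol is activated and displaced, while the hindered secondary C13 hydroxyl is not.

Step 25
Reactants: 31 bromo alcohol
Product: 32 macrocyclic ether (O links C1 and C13)
Conditions: NaH, Bu4NI (cat.), THF (0.002 M, slow addition), 40 °C
Reagents that add atoms: none
Why: Intramolecular Williamson etherification under high dilution; the C13 alkoxide displaces the primary allylic halide in an SN2 reaction, so the C13 configuration and the E alkene are retained. The ring formed has thirteen atoms by the shortest path and is free of medium-ring strain.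

Step 26
Reactants: 32 macrocyclic ether
Product: 33 ring C carbinol (C1–OH; C12=C13)
Conditions: n-BuLi, THF, −78 → −30 °C; aq. NH4Cl
Reagents that add atoms: none
Why: n-BuLi removes a proton from C1, the only CH2 that is both allylic and bound to oxygen, and the carbanion attacks C11 through a five-membered envelope transition state while the O–C13 bond breaks and the double bond moves to C12=C13. The closest known reaction type is the [2,3]-Wittig ring contraction of macrocyclic bis-allylic ethers to medium-ring homoallylic alcohols. Ring C is closed by contraction of the thirteen-membered ether (fourteen atoms through the allyl unit) to the eleven-membered carbocycle, not by end-to-end cyclisation. The shift is suprafacial across C11–C12–C13, so the new C11 centre is controlled by the α-oxygen at C13 and C1 is attached on the α-face. The C1 carbinol centre is set by the envelope geometry and is removed in step 28. The step needs C1 deprotonation rather than deprotonation at C13, C7 or C16, which are all hindered methines, or at the doubly allylic C10–H, which bears no oxygen. It also needs the concerted [2,3] path rather than the radical [1,2] path, which the low temperature and the ring-held proximity of C1 and C11 favour. Silyl ethers are the only other functional groups, so nothing else reacts with the base.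

Step 27
Reactants: 33 carbinol
Product: 34 12,13-dihydro carbinol
Conditions: KO2CN=NCO2K, AcOH, MeOH/CH2Cl2, 0 °C → rt
Reagents that add atoms: none
Why: Diimide reduction by concerted syn transfer of H2; the strained cis cyclopentene should react ahead of the trans C2=C3 bond, and the tetrasubstituted C8=C9 bond is inert. The reagent is dosed and the reaction stopped once the cyclopentene is consumed.

Step 28
Reactants: 34 carbinol
Product: 35 C1 enone
Conditions: Dess–Martin periodinane, NaHCO3, CH2Cl2, 0 °C
Reagents that add atoms: none
Why: Buffered Dess–Martin oxidation of the allylic alcohol; the non-basic medium leaves the C11 centre α to the new ketone intact.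

Step 29
Reactants: 35 enone
Product: 36 diene (C20=C1–C2=C3)
Conditions: Cp2TiMe2, toluene, 65 °C, dark
Reagents that add atoms: dimethyltitanocene, C[Ti](C)(C1C=CC=C1)C1C=CC=C1
Why: Petasis methylenation; the titanium methylidene is not basic, so the enolisable C11 is not epimerised, and 1,2-methylenation of the enone gives the 2-substituted diene.

Step 30
Reactants: 36 tris-silyl ether
Product: 37 7,15-diol (16-OTBS retained)
Conditions: HF·pyridine, pyridine, THF, 0 °C
Reagents that add atoms: none
Why: Selective desilylation; triethylsilyl ethers are cleaved by buffered fluoride well before a secondary tert-butyldimethylsilyl ether, and the buffered medium spares the diene.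

Step 31
Reactants: 37 diol
Product: 38 7,15-diacetate
Conditions: Ac2O, pyridine, 4-(dimethylamino)pyridine, CH2Cl2, rt
Reagents that add atoms: acetic anhydride, CC(=O)OC(C)=O
Why: Nucleophile-catalysed acetylation of both secondary hydroxyls while C16 is still silylated, which fixes the acetate pattern of the target.

Step 32
Reactants: 38 silyl ether
Product: 39 target (CNP0323842.1)
Conditions: HF·pyridine, THF, rt
Reagents that add atoms: none
Why: Fluoride desilylation under weakly acidic conditions, which avoids base-induced acetyl migration from C15 to C16 and leaves the diene and the allylic acetate intact.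

## Compound list

1 | 2-methylcyclopentane-1,3-dione | CC1C(=O)CCC1=O | starting material
2 | pent-1-en-3-one | CCC(=O)C=C | starting material
3 | 2-methyl-2-(3-oxopentyl)cyclopentane-1,3-dione | CCC(=O)CCC1(C)C(=O)CCC1=O | intermediate
4 | (R)-4,7a-dimethyl-2,3,7,7a-tetrahydro-1H-indene-1,5(6H)-dione (C8 enone, C13 ketone) | O=C1C(C)=C2CCC(=O)[C@]2(C)CC1 | intermediate
5 | C13 ethylene ketal of 4, (7a′R)-4′,7a′-dimethyl-2′,3′,7′,7a′-tetrahydrospiro[1,3-dioxolane-2,1′-inden]-5′(6′H)-one | O=C1C(C)=C2CCC3(OCCO3)[C@]2(C)CC1 | intermediate
6 | kinetic trimethylsilyl dienol ether of 5 (C8–OSiMe3; C8=C16; C9=C10) | C[Si](C)(C)OC=1C(C)=C2CCC3(OCCO3)[C@]2(C)CC=1 | intermediate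
7 | cross-conjugated dienone (C15=C16, C9=C10, C8=O; C13 ketal; 14R) | O=C1C(C)=C2CCC3(OCCO3)[C@]2(C)C=C1 | intermediate
8 | 15α,16α-diol of 7 (both hydroxyls trans to the C14 methyl) | O=C1C(C)=C2CCC3(OCCO3)[C@]2(C)[C@H](O)[C@@H]1O | intermediate
9 | 16α-O-tert-butyldimethylsilyl ether of 8 (15α-OH free) | O=C1C(C)=C2CCC3(OCCO3)[C@]2(C)[C@H](O)[C@@H]1O[Si](C)(C)C(C)(C)C | intermediate
10 | cis-fused C8 dimethylphenylsilyl enol ether (C8=C9) with 15α-OSiMe2Ph and 16α-OTBS; C10–H β | C[Si](C)(c1ccccc1)OC2=C(C)[C@@H]3CCC4(OCCO4)[C@]3(C)[C@H](O[Si](C)(C)c5ccccc5)[C@@H]2O[Si](C)(C)C(C)(C)C | intermediate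
11 | cis-fused C8 enol triflate with 15α-OSiMe2Ph and 16α-OTBS | FC(F)(F)S(=O)(=O)OC2=C(C)[C@@H]3CCC4(OCCO4)[C@]3(C)[C@H](O[Si](C)(C)c5ccccc5)[C@@H]2O[Si](C)(C)C(C)(C)C | intermediate
12 | cis-fused C8 enol triflate (C8=C9), 15α-OH, 16α-OTBS, C13 ketal, C10–H β | FC(F)(F)S(=O)(=O)OC2=C(C)[C@@H]3CCC4(OCCO4)[C@]3(C)[C@H](O)[C@@H]2O[Si](C)(C)C(C)(C)C | intermediate
13 | C15 ketone of 12 (16α-OTBS, C13 ketal) | FC(F)(F)S(=O)(=O)OC2=C(C)[C@@H]3CCC4(OCCO4)[C@]3(C)C(=O)[C@@H]2O[Si](C)(C)C(C)(C)C | intermediate
14 | C13,C15-diketone (C8 enol triflate, 16α-OTBS) | FC(F)(F)S(=O)(=O)OC2=C(C)[C@@H]3CCC(=O)[C@]3(C)C(=O)[C@@H]2O[Si](C)(C)C(C)(C)C | intermediate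
15 | ring A enone (C11=C12–C13=O) with C15 ketone | FC(F)(F)S(=O)(=O)OC2=C(C)[C@@H]3C=CC(=O)[C@]3(C)C(=O)[C@@H]2O[Si](C)(C)C(C)(C)C | intermediate
16 | 13α-allylic alcohol (C11=C12), C15 ketone | FC(F)(F)S(=O)(=O)OC2=C(C)[C@@H]3C=C[C@H](O)[C@]3(C)C(=O)[C@@H]2O[Si](C)(C)C(C)(C)C | intermediate
17 | 13α,15β-diol (16α-OTBS, C8 enol triflate, C11=C12) | FC(F)(F)S(=O)(=O)OC2=C(C)[C@@H]3C=C[C@H](O)[C@]3(C)[C@@H](O)[C@@H]2O[Si](C)(C)C(C)(C)C | intermediate
18 | 13α-benzoate of 17 (15β-OH free) | FC(F)(F)S(=O)(=O)OC2=C(C)[C@@H]3C=C[C@H](OC(=O)c4ccccc4)[C@]3(C)[C@@H](O)[C@@H]2O[Si](C)(C)C(C)(C)C | intermediate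
19 | 3-methylglutaric anhydride | CC1CC(=O)OC(=O)C1 | starting material
20 | methyl hydrogen (R)-3-methylglutarate | COC(=O)C[C@H](C)CC(=O)O | intermediate
21 | methyl (R)-5-hydroxy-3-methylpentanoate | COC(=O)C[C@H](C)CCO | intermediate
22 | (R)-4-methyltetrahydro-2H-pyran-2-one | O=C1C[C@H](C)CCO1 | intermediate
23 | (4R)-4-methyltetrahydro-2H-pyran-2-ol (anomer mixture) | OC1C[C@H](C)CCO1 | intermediate
24 | ethyl (2E,5S)-7-hydroxy-5-methylhept-2-enoate | CCOC(=O)/C=C/C[C@H](C)CCO | intermediate
25 | ethyl (2E,5S)-5-methyl-7-oxohept-2-enoate | CCOC(=O)/C=C/C[C@H](C)CC=O | intermediate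
26 | coupled C7 allylic alcohols (C7 epimers; chain C1 ester, E C2=C3, 5S; core as in 18) | CCOC(=O)/C=C/C[C@H](C)CC(O)C2=C(C)[C@@H]3C=C[C@H](OC(=O)c4ccccc4)[C@]3(C)[C@@H](O)[C@@H]2O[Si](C)(C)C(C)(C)C | intermediate
27 | C7 enone | CCOC(=O)/C=C/C[C@H](C)CC(=O)C2=C(C)[C@@H]3C=C[C@H](OC(=O)c4ccccc4)[C@]3(C)[C@@H](O)[C@@H]2O[Si](C)(C)C(C)(C)C | intermediate
28 | (7S)-allylic alcohol (15β-OH free, 13α-OBz, 16α-OTBS) | CCOC(=O)/C=C/C[C@H](C)C[C@H](O)C2=C(C)[C@@H]3C=C[C@H](OC(=O)c4ccccc4)[C@]3(C)[C@@H](O)[C@@H]2O[Si](C)(C)C(C)(C)C | intermediate
29 | 7,15-bis(triethylsilyl) ether of 28 | CCOC(=O)/C=C/C[C@H](C)C[C@H](O[Si](CC)(CC)CC)C2=C(C)[C@@H]3C=C[C@H](OC(=O)c4ccccc4)[C@]3(C)[C@@H](O[Si](CC)(CC)CC)[C@@H]2O[Si](C)(C)C(C)(C)C | intermediate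
30 | C1,C13-diol (E allylic alcohol at C1; 13α-OH; 7,15-OTES; 16-OTBS) | OC/C=C/C[C@H](C)C[C@H](O[Si](CC)(CC)CC)C2=C(C)[C@@H]3C=C[C@H](O)[C@]3(C)[C@@H](O[Si](CC)(CC)CC)[C@@H]2O[Si](C)(C)C(C)(C)C | intermediate
31 | C1 allylic bromide (13α-OH free) | BrC/C=C/C[C@H](C)C[C@H](O[Si](CC)(CC)CC)C2=C(C)[C@@H]3C=C[C@H](O)[C@]3(C)[C@@H](O[Si](CC)(CC)CC)[C@@H]2O[Si](C)(C)C(C)(C)C | intermediate
32 | macrocyclic ether: O bridges C1 and C13 (13α), C11=C12 in ring A, E C2=C3, 7S and 15β OTES, 16α-OTBS | C1/C=C/C[C@H](C)C[C@H](O[Si](CC)(CC)CC)C2=C(C)[C@@H]3C=C[C@H](O1)[C@]3(C)[C@@H](O[Si](CC)(CC)CC)[C@@H]2O[Si](C)(C)C(C)(C)C | intermediate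
33 | ring C carbinol: C1–OH, C1 bonded to C11 on the α-face, C12=C13, E C2=C3 | O[C@@H]1/C=C/C[C@H](C)C[C@H](O[Si](CC)(CC)CC)C2=C(C)[C@@H]3[C@H]1C=C[C@]3(C)[C@@H](O[Si](CC)(CC)CC)[C@@H]2O[Si](C)(C)C(C)(C)C | intermediate
34 | 12,13-dihydro derivative of 33 | O[C@@H]1/C=C/C[C@H](C)C[C@H](O[Si](CC)(CC)CC)C2=C(C)[C@@H]3[C@H]1CC[C@]3(C)[C@@H](O[Si](CC)(CC)CC)[C@@H]2O[Si](C)(C)C(C)(C)C | intermediate
35 | C1 enone (C1=O conjugated to E C2=C3) | O=C1/C=C/C[C@H](C)C[C@H](O[Si](CC)(CC)CC)C2=C(C)[C@@H]3[C@H]1CC[C@]3(C)[C@@H](O[Si](CC)(CC)CC)[C@@H]2O[Si](C)(C)C(C)(C)C | intermediate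
36 | diene with 7,15-OTES and 16-OTBS | C=C1/C=C/C[C@H](C)C[C@H](O[Si](CC)(CC)CC)C2=C(C)[C@@H]3[C@H]1CC[C@]3(C)[C@@H](O[Si](CC)(CC)CC)[C@@H]2O[Si](C)(C)C(C)(C)C | intermediate
37 | 7,15-diol with 16-OTBS | C=C1/C=C/C[C@H](C)C[C@H](O)C2=C(C)[C@@H]3[C@H]1CC[C@]3(C)[C@@H](O)[C@@H]2O[Si](C)(C)C(C)(C)C | intermediate
38 | 7,15-diacetate with 16-OTBS | C=C1/C=C/C[C@H](C)C[C@H](OC(C)=O)C2=C(C)[C@@H]3[C@H]1CC[C@]3(C)[C@@H](OC(C)=O)[C@@H]2O[Si](C)(C)C(C)(C)C | intermediate
39 | CNP0323842.1 | C=C1/C=C/C[C@H](C)C[C@H](OC(C)=O)C2=C(C)[C@@H]3[C@H]1CC[C@]3(C)[C@@H](OC(C)=O)[C@@H]2O | target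

## Step count and least certain steps

Total: 32 steps. Longest linear sequence: 27 steps (steps 1–13 and 19–32); the chain branch (steps 14–18) joins at step 19.

**Step 26 (key step).** The most likely failures are competing deprotonation at C13 or at the doubly allylic C10–H, and leakage into the radical [1,2]-shift, either of which would give isomeric or ring-opened material. The substrate has one CH2 against several hindered methines, but the selectivity is kinetic.
Fallback, from 31, back at 35: the C1–C11 bond is formed by palladium-catalysed allylic alkylation. Bromide 31 and PhSO2Na (DMF) give the allylic sulfone F1. ClCO2Me/pyridine converts its C13 hydroxyl into the sulfone carbonate F2. Pd(PPh3)4 under high dilution ionises the ring A carbonate with inversion, and the sulfonyl-stabilised C1 carbanion attacks the less hindered C11 terminus from the α-face (net retention, the same facial result as the sigmatropic shift) to give the macrocyclic sulfone F3. Deprotonation with LiN(i-Pr)2 and oxidation of the sulfonyl carbanion with bis(trimethylsilyl) peroxide gives the dienone F4. Hydrogenation of its isolated cyclopentene with H2/RhCl(PPh3)3 leads to 35.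

**Step 11.** Hydride may approach the ring A enone from the α-face instead, giving the 13β-alcohol; the facial bias of a cis-fused cyclopentenone between a methyl and an acyl branch is not secure, and both C11 and C15 depend on it.
Fallback, from 15, back at 16: the 13β-alcohol F5 is accepted and inverted by a Mitsunobu reaction (4-nitrobenzoic acid, PPh3, diisopropyl azodicarboxylate) to the 13α 4-nitrobenzoate F6, and mild methanolysis (Et3N, MeOH) gives 16.

**Step 7.** The tetrasubstituted enone may be reduced slowly, and hydride delivery to C10 may lose facial selectivity, eroding the cis ring fusion; the multi-stage enolate transfer may also lose material.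
Fallback, from 9, back at 12: hydrogenation (H2, Pd/C, EtOAc) gives the cis-fused saturated ketone F7. Me3SiCl/imidazole masks the C15 hydroxyl as the trimethylsilyl ether F8, which removes the retro-aldol pathway. KN(SiMe3)2/PhNTf2 at −78 °C forms the enol triflate F9 towards C9, since C16–H is deactivated by its oxygen. Citric acid in methanol then gives 12.

**Step 25.** The hindered secondary alkoxide may react slowly, so that elimination of HBr or intermolecular etherification competes with ring closure.
Fallback, from 30, back at 32: ClCO2Me/pyridine at −20 °C acylates the primary hydroxyl to the allylic carbonate F10. Pd(PPh3)4 in dilute THF ionises it, and the C13 alkoxide, freed by the methoxide that is released, attacks the unsubstituted terminus of the allylpalladium unit (Tsuji–Trost etherification) to give 32.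

**Step 27.** Diimide may not discriminate well enough between the cyclopentene and the trans C2=C3 bond, leading to over-reduction.
Fallback, from 33, back at 35: the order is changed. Dess–Martin oxidation first gives the dienone F4 (described above), in which C2=C3 is conjugated. H2/RhCl(PPh3)3 then saturates the isolated cis cyclopentene, which this catalyst reduces far faster than a conjugated trans alkene, to give 35.

## Further compounds

F1 | step 26 | C1 phenyl sulfone of 31 (13α-OH free) | O=S(=O)(c1ccccc1)C/C=C/C[C@H](C)C[C@H](O[Si](CC)(CC)CC)C2=C(C)[C@@H]3C=C[C@H](O)[C@]3(C)[C@@H](O[Si](CC)(CC)CC)[C@@H]2O[Si](C)(C)C(C)(C)C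
F2 | step 26 | 13α methyl carbonate of F1 | O=S(=O)(c1ccccc1)C/C=C/C[C@H](C)C[C@H](O[Si](CC)(CC)CC)C2=C(C)[C@@H]3C=C[C@H](OC(=O)OC)[C@]3(C)[C@@H](O[Si](CC)(CC)CC)[C@@H]2O[Si](C)(C)C(C)(C)C
F3 | step 26 | macrocyclic sulfone (C1–SO2Ph bonded to C11 on the α-face; C12=C13) | O=S(=O)(c4ccccc4)C1/C=C/C[C@H](C)C[C@H](O[Si](CC)(CC)CC)C2=C(C)[C@@H]3[C@H]1C=C[C@]3(C)[C@@H](O[Si](CC)(CC)CC)[C@@H]2O[Si](C)(C)C(C)(C)C
F4 | step 26 | dienone (C1=O, E C2=C3, C12=C13) | O=C1/C=C/C[C@H](C)C[C@H](O[Si](CC)(CC)CC)C2=C(C)[C@@H]3[C@H]1C=C[C@]3(C)[C@@H](O[Si](CC)(CC)CC)[C@@H]2O[Si](C)(C)C(C)(C)C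
F5 | step 11 | 13β-allylic alcohol (C13 epimer of 16) | FC(F)(F)S(=O)(=O)OC2=C(C)[C@@H]3C=C[C@@H](O)[C@]3(C)C(=O)[C@@H]2O[Si](C)(C)C(C)(C)C
F6 | step 11 | 13α 4-nitrobenzoate | FC(F)(F)S(=O)(=O)OC2=C(C)[C@@H]3C=C[C@H](OC(=O)c4ccc(cc4)[N+](=O)[O-])[C@]3(C)C(=O)[C@@H]2O[Si](C)(C)C(C)(C)C
F7 | step 7 | cis-fused saturated C8 ketone (C9 epimers; 15α-OH, 16α-OTBS, C13 ketal) | O=C1C(C)[C@@H]2CCC3(OCCO3)[C@]2(C)[C@H](O)[C@@H]1O[Si](C)(C)C(C)(C)C
F8 | step 7 | 15α trimethylsilyl ether of F7 | O=C1C(C)[C@@H]2CCC3(OCCO3)[C@]2(C)[C@H](O[Si](C)(C)C)[C@@H]1O[Si](C)(C)C(C)(C)C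
F9 | step 7 | C8 enol triflate with 15α-OSiMe3 | FC(F)(F)S(=O)(=O)OC2=C(C)[C@@H]3CCC4(OCCO4)[C@]3(C)[C@H](O[Si](C)(C)C)[C@@H]2O[Si](C)(C)C(C)(C)C
F10 | step 25 | C1 methyl carbonate of 30 (13α-OH free) | COC(=O)OC/C=C/C[C@H](C)C[C@H](O[Si](CC)(CC)CC)C2=C(C)[C@@H]3C=C[C@H](O)[C@]3(C)[C@@H](O[Si](CC)(CC)CC)[C@@H]2O[Si](C)(C)C(C)(C)C
A1 | alternative 1 | Z-iodoenone with cyclopentene (Heck substrate) | I/C(C)=C\C(=O)[C@H](OCc1ccc(OC)cc1)[C@@]1(C)CCC(CO[Si](C)(C)C(C)(C)C)=C1
A2 | alternative 1 | cis-fused hydrindadienone with C16 ketone and C11=C12 (Heck product) | C1=C(C)[C@@H]2C(CO[Si](C)(C)C(C)(C)C)=CC[C@]2(C)[C@@H](OCc3ccc(OC)cc3)C1=O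
A3 | alternative 2 | seco C1 alkenyl iodide / C2 E alkenylstannane (Stille substrate) | CCCC[Sn](CCCC)(CCCC)/C=C/C[C@H](C)C[C@H](OC(C)=O)C2=C(C)[C@@H]3[C@H](C(I)=C)CC[C@]3(C)[C@@H](OC(C)=O)[C@@H]2O[Si](CC)(CC)CC
A4 | alternative 2 | C16 triethylsilyl ether of the target (Stille product) | C=C1/C=C/C[C@H](C)C[C@H](OC(C)=O)C2=C(C)[C@@H]3[C@H]1CC[C@]3(C)[C@@H](OC(C)=O)[C@@H]2O[Si](CC)(CC)CC
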